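**Retrosynthetic overview**
1. Last bond, C8–prenyl. The target is an isomer of the prenyl ester of its own aromatic ring-A precursor. A palladium-catalysed ester-to-carbon prenyl transfer dearomatises ring A and sets the C8 quaternary centre. The ester comes from a dihydrocoumarin lactone plus prenol.
2. C8–CH2 bond: reductive alkylation through an ortho-quinone methide, joining a tricyclic phenol to a cis-cyclobutanecarbaldehyde.
3. Key step: the cyclobutane is made by photochemical Wolff ring contraction of a 5-diazo-2,2-dimethyl-3-isopropenylcyclopentanone. That ketone comes from 2-methylcyclopentenone by asymmetric conjugate addition and methylation.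
4. Tricyclic phenol: resorcinol → phloroglucinol → Pechmann coumarin → asymmetric conjugate reduction → C-tigloylation → asymmetric oxa-Michael closure.
5. Ring order: aromatic ring A, then the temporary lactone ring (it masks CO2H and 5-OH), then the pyranone ring. In parallel, cyclopentanone → cyclobutane. Last, the lactone is opened and ring A is dearomatised.

Numbering: target positions are chromanone positions O1, C2, C3, C4 (C=O), C4a, C5 (OH), C6 (side chain), C7 (C=O), C8 (quaternary), C8a.
Assumption: where the sense of induction of a chiral catalyst is extrapolated to a new substrate, the named antipode is the one expected by analogy; both antipodes are commercial and the other is used if the opposite sense is found.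

**Step 1**
Reactants: 1 2-methylcyclopent-2-en-1-one; 2 isopropenylmagnesium bromide
Product: 4 (3S)-2,2-dimethyl-3-(prop-1-en-2-yl)cyclopentan-1-one, via bromomagnesium enolate 3 (not isolated)
Conditions: CuBr·SMe2 (5 mol %), (R)-1-[(S)-2-(dicyclohexylphosphino)ferrocenyl]ethyldiphenylphosphine (6 mol %), t-BuOMe, −78 °C; then MeI (5 equiv), DMPU, −78 °C to rt
Reagents that add atoms: iodomethane, CI
Why: Copper-catalysed asymmetric conjugate addition of a Grignard reagent with trapping of the regiodefined magnesium enolate (tandem conjugate addition–alkylation): the ferrocenyl diphosphine–copper complex delivers the isopropenyl group to one enone face and sets C3 as (S), and methylation can only occur at C2, which becomes the stereocentre-free gem-dimethyl carbon.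

**Step 2**
Reactants: 4 (3S)-2,2-dimethyl-3-(prop-1-en-2-yl)cyclopentan-1-one
Product: 6 (3S)-5-diazo-2,2-dimethyl-3-(prop-1-en-2-yl)cyclopentan-1-one, via trifluoroacetyl ketone 5 (not isolated)
Conditions: LiN(SiMe3)2, THF, −78 °C; CF3CO2CH2CF3; 5 % HCl wash; then MsN3, Et3N, H2O (1 equiv), MeCN, rt
Reagents that add atoms: methanesulfonyl azide, CS(=O)(=O)N=[N+]=[N-]
Why: Detrifluoroacetylative diazo transfer (Regitz type): C5 is the only enolisable position, its trifluoroacetyl derivative 5 takes up the diazo group and loses the activating acyl group, and C3 is untouched.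

**Step 3 (key step)**
Reactants: 6 (3S)-5-diazo-2,2-dimethyl-3-(prop-1-en-2-yl)cyclopentan-1-one
Product: 9 (1S,3S)-2,2-dimethyl-3-(prop-1-en-2-yl)cyclobutane-1-carbaldehyde, via cyclobutylidene ketene 7 (not isolated), via Weinreb amide 8 (not isolated)
Conditions: hν (365 nm), MeNHOMe (1.2 equiv), THF, 0 °C; then i-Bu2AlH (2.5 equiv), −78 °C; aq. potassium sodium tartrate
Reagents that add atoms: none
Why: Photochemical Wolff rearrangement (ring contraction): loss of N2 with a 1,2-shift of the quaternary C2 from the carbonyl carbon to the diazo carbon contracts the cyclopentanone to ketene 7, the amine adds, the resulting enol is protonated at C1 from the face opposite the isopropenyl group so that the carbonyl group ends up cis to it and C1 is set as (S), and the Weinreb amide stops the i-Bu2AlH reduction at the aldehyde.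

**Step 4**
Reactants: 10 resorcinol
Product: 12 phloroglucinol (benzene-1,3,5-triol), via triboryl arene 11 (not isolated)
Conditions: HBpin (3.5 equiv), [Ir(OMe)(cod)]2 (1.5 mol %), dtbpy (3 mol %), THF, rt to 80 °C; then KHSO5 (as 2KHSO5·KHSO4·K2SO4), acetone/H2O, 0 °C; NaHSO3
Reagents that add atoms: potassium peroxymonosulfate, [K+].[O-]S(=O)(=O)OO
Why: Iridium-catalysed, sterically governed C–H borylation followed by C–B oxidation: both OH groups are masked in situ as O-Bpin, C5 is the only C–H without an ortho substituent, and oxidation plus hydrolysis of all B–O bonds gives the triol; no stereocentre.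

**Step 5**
Reactants: 13 hexanal; 14 ethyl diazoacetate
Product: 15 ethyl 3-oxooctanoate
Conditions: SnCl2 (10 mol %), CH2Cl2, rt
Reagents that add atoms: none
Why: Roskamp reaction: Lewis-acid-catalysed addition of the diazoacetate to the aldehyde, then a 1,2-hydride shift with loss of N2, gives the β-keto ester directly; no stereocentre.

**Step 6**
Reactants: 12 phloroglucinol; 15 ethyl 3-oxooctanoate
Product: 16 5,7-dihydroxy-4-pentyl-2H-chromen-2-one
Conditions: CF3SO3H, 0 °C to rt
Reagents that add atoms: none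
Why: Pechmann condensation: transesterification, ring closure onto the very electron-rich arene and dehydration, with only one product possible because phloroglucinol is threefold symmetric; no stereocentre.

**Step 7**
Reactants: 16 5,7-dihydroxy-4-pentyl-2H-chromen-2-one
Product: 17 (4S)-5,7-dihydroxy-4-pentyl-3,4-dihydro-2H-chromen-2-one
Conditions: Cu(OAc)2·H2O (5 mol %), (R)-DTBM-SEGPHOS (5.5 mol %), (EtO)2MeSiH (6 equiv), t-BuOH (3 equiv), PhMe/THF, 0 °C to rt; 1 M HCl/MeOH work-up
Reagents that add atoms: none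
Why: Copper hydride-catalysed asymmetric conjugate reduction of a 4-substituted coumarin: the bulky bisphosphine-ligated copper hydride adds hydride to one face of C4 and sets it as (S), t-BuOH protonates the copper enolate so that the lactone survives, and the phenols only consume extra silane.

**Step 8**
Reactants: 17 (4S)-5,7-dihydroxy-4-pentyl-3,4-dihydro-2H-chromen-2-one; 18 tigloyl chloride ((2E)-2-methylbut-2-enoyl chloride)
Product: 19 (4S)-5,7-dihydroxy-8-[(2E)-2-methylbut-2-enoyl]-4-pentyl-3,4-dihydro-2H-chromen-2-one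
Conditions: AlCl3 (4 equiv), ClCH2CH2Cl/PhNO2, 50 °C; cold 1 M HCl quench
Reagents that add atoms: none
Why: Friedel–Crafts acylation: C8 lies between the ring-tied lactone oxygen and one aluminium phenoxide, so it is less shielded than C6, which lies between two aluminium phenoxides (one pushed toward it by the pentyl-bearing peri carbon); this is the site preference of 4-alkyl-5,7-dihydroxycoumarins, the chelated enone does not cyclise until base is added, and no stereocentre is formed.

**Step 9**
Reactants: 19 (4S)-5,7-dihydroxy-8-[(2E)-2-methylbut-2-enoyl]-4-pentyl-3,4-dihydro-2H-chromen-2-one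
Product: 21 (4S,8R,9R)-5-hydroxy-8,9-dimethyl-4-pentyl-3,4,8,9-tetrahydro-2H,10H-pyrano[2,3-f]chromene-2,10-dione, via cis-chromanone 20 (not isolated)
Conditions: (−)-quinine (20 mol %), PhCl, 15 °C; then MgI2 (1.5 equiv), 40 °C
Reagents that add atoms: none
Why: Cinchona-alkaloid-catalysed intramolecular oxa-Michael addition followed by epimerisation through soft enolisation: the lactone blocks the other ortho oxygen so only 7-OH can close, quinine guides it onto one face of the tigloyl β-carbon and sets the O-bearing carbon as (R) with kinetic cis protonation (20), and MgI2 plus the amine enolises only the ketone α-carbon so that it relaxes to the more stable trans (R,R) pair without ring opening.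

**Step 10**
Reactants: 21 (4S,8R,9R)-5-hydroxy-8,9-dimethyl-4-pentyl-3,4,8,9-tetrahydro-2H,10H-pyrano[2,3-f]chromene-2,10-dione; 9 (1S,3S)-2,2-dimethyl-3-(prop-1-en-2-yl)cyclobutane-1-carbaldehyde
Product: 24 (4S,8R,9R)-6-{[(1R,3S)-2,2-dimethyl-3-(prop-1-en-2-yl)cyclobutyl]methyl}-5-hydroxy-8,9-dimethyl-4-pentyl-3,4,8,9-tetrahydro-2H,10H-pyrano[2,3-f]chromene-2,10-dione, via benzodioxaborin 22 (not isolated), via ortho-quinone methide 23 (not isolated)
Conditions: PhB(OH)2 (1.2 equiv), EtCO2H (0.5 equiv), PhMe, reflux, Dean–Stark; then Hantzsch ester (diethyl 2,6-dimethyl-1,4-dihydropyridine-3,5-dicarboxylate, 2 equiv), reflux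
Reagents that add atoms: none
Why: Nagata-type boronic-acid-templated ortho-hydroxyalkylation followed by ortho-quinone methide transfer hydrogenation (reductive alkylation): the boron tether brings the aldehyde to the only free ring carbon (target C8, ortho to the only free OH), thermal collapse of 22 gives 23, the Hantzsch ester reduces its exocyclic carbon without touching ketone, lactone or alkene, no amine or strong acid is present that could epimerise the cyclobutane carbon or protonate the isopropenyl group, and no new stereocentre is formed.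

**Step 11**
Reactants: 24 (4S,8R,9R)-6-{[(1R,3S)-2,2-dimethyl-3-(prop-1-en-2-yl)cyclobutyl]methyl}-5-hydroxy-8,9-dimethyl-4-pentyl-3,4,8,9-tetrahydro-2H,10H-pyrano[2,3-f]chromene-2,10-dione; 25 prenol (3-methylbut-2-en-1-ol)
Product: 27 (3S)-3-[(2R,3R,8R)-8-{[(1R,3S)-2,2-dimethyl-3-(prop-1-en-2-yl)cyclobutyl]methyl}-5-hydroxy-2,3-dimethyl-8-(3-methylbut-2-en-1-yl)-4,7-dioxo-3,4,7,8-tetrahydro-2H-chromen-6-yl]octanoic acid (CNP0208815.1), via prenyl ester 26 (not isolated)
Conditions: KN(SiMe3)2 (1.0 equiv), THF, −40 °C; KOCH2CH=CMe2 [from 25 (1.05 equiv) + KN(SiMe3)2 (1.05 equiv)], −40 to 0 °C; then Pd2(dba)3·CHCl3 (2.5 mol %), (R,R)-ANDEN-phenyl Trost ligand (7.5 mol %), THF/PhMe, 0 °C to rt (40 °C if slow); cold 1 M HCl to pH 3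
Reagents that add atoms: none
Why: Proposed new method: a ligand-controlled, dearomative ester-to-carbon prenyl transfer in which the alkoxide opens the aryl lactone (alkoxide traded for a far more stable phenoxide) to give 26 as its bis-phenoxide, zerovalent palladium ionises the prenyl ester with the tethered carboxylate as leaving group, and the π-prenylpalladium cation is attacked at its unsubstituted terminus by C8 of the phloroglucinol-type dianion; O-prenyl ethers and the ester itself re-ionise so only C–C bond formation is irreversible, C6 is shielded by its secondary alkyl group, the product is drained as a stabilised enolate/carboxylate, the chiral pocket of the diamide diphosphine selects the face of the planar nucleophile and sets C8 as (R), and the closest known reactions are Tsuji–Trost asymmetric prenylation of prochiral carbon nucleophiles and palladium-catalysed allylic dearomatisation of naphthols and acylphloroglucinols.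

**Compound list**
1 | 2-methylcyclopent-2-en-1-one | CC1=CCCC1=O | starting material
2 | isopropenylmagnesium bromide | C=C(C)[Mg]Br | starting material
3 | bromomagnesium (3S)-2-methyl-3-(prop-1-en-2-yl)cyclopent-1-en-1-olate | C=C(C)[C@@H]1CCC(O[Mg]Br)=C1C | intermediate
4 | (3S)-2,2-dimethyl-3-(prop-1-en-2-yl)cyclopentan-1-one | C=C(C)[C@@H]1CCC(=O)C1(C)C | intermediate
5 | (3S)-2,2-dimethyl-3-(prop-1-en-2-yl)-5-(trifluoroacetyl)cyclopentan-1-one (keto–enol mixture, C5 undefined) | C=C(C)[C@@H]1CC(C(=O)C(F)(F)F)C(=O)C1(C)C | intermediate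
6 | (3S)-5-diazo-2,2-dimethyl-3-(prop-1-en-2-yl)cyclopentan-1-one | C=C(C)[C@@H]1CC(=[N+]=[N-])C(=O)C1(C)C | intermediate
7 | [(3S)-2,2-dimethyl-3-(prop-1-en-2-yl)cyclobutylidene]methanone (ketene) | C=C(C)[C@@H]1CC(=C=O)C1(C)C | intermediate
8 | (1S,3S)-N-methoxy-N,2,2-trimethyl-3-(prop-1-en-2-yl)cyclobutane-1-carboxamide (cis) | C=C(C)[C@@H]1C[C@H](C(=O)N(C)OC)C1(C)C | intermediate
9 | (1S,3S)-2,2-dimethyl-3-(prop-1-en-2-yl)cyclobutane-1-carbaldehyde (cis) | C=C(C)[C@@H]1C[C@H](C=O)C1(C)C | intermediate
10 | resorcinol | Oc1cccc(O)c1 | starting material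
11 | 1,3-bis(pinacolboryloxy)-5-(pinacolboryl)benzene | CC1(C)OB(Oc2cc(OB3OC(C)(C)C(C)(C)O3)cc(B3OC(C)(C)C(C)(C)O3)c2)OC1(C)C | intermediate
12 | phloroglucinol | Oc1cc(O)cc(O)c1 | intermediate
13 | hexanal | CCCCCC=O | starting material
14 | ethyl diazoacetate | CCOC(=O)C=[N+]=[N-] | starting material
15 | ethyl 3-oxooctanoate | CCCCCC(=O)CC(=O)OCC | intermediate
16 | 5,7-dihydroxy-4-pentyl-2H-chromen-2-one | CCCCCC1=CC(=O)Oc2cc(O)cc(O)c21 | intermediate
17 | (4S)-5,7-dihydroxy-4-pentyl-3,4-dihydro-2H-chromen-2-one | CCCCC[C@H]1CC(=O)Oc2cc(O)cc(O)c21 | intermediate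
18 | tigloyl chloride | C/C=C(\C)C(=O)Cl | starting material
19 | (4S)-5,7-dihydroxy-8-[(2E)-2-methylbut-2-enoyl]-4-pentyl-3,4-dihydro-2H-chromen-2-one | CCCCC[C@H]1CC(=O)Oc2c(C(=O)/C(C)=C/C)c(O)cc(O)c21 | intermediate
20 | (4S,8R,9S)-5-hydroxy-8,9-dimethyl-4-pentyl-3,4,8,9-tetrahydro-2H,10H-pyrano[2,3-f]chromene-2,10-dione (cis-dimethyl) | CCCCC[C@H]1CC(=O)Oc2c1c(O)cc3c2C(=O)[C@@H](C)[C@@H](C)O3 | intermediate
21 | (4S,8R,9R)-5-hydroxy-8,9-dimethyl-4-pentyl-3,4,8,9-tetrahydro-2H,10H-pyrano[2,3-f]chromene-2,10-dione (trans-dimethyl) | CCCCC[C@H]1CC(=O)Oc2c1c(O)cc3c2C(=O)[C@H](C)[C@@H](C)O3 | intermediate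
22 | 2-phenyl-4H-1,3,2-benzodioxaborin built on O5/C6 of 21, its C4 carrying the cis-cyclobutyl group of 9 (benzylic configuration undefined) | CCCCC[C@H]1CC(=O)Oc2c1c5OB(c6ccccc6)OC([C@H]4C[C@@H](C(C)=C)C4(C)C)c5c3c2C(=O)[C@H](C)[C@@H](C)O3 | intermediate
23 | ortho-quinone methide of 21: C5=O and exocyclic C6=CH–(cis-cyclobutyl), alkene geometry undefined | CCCCC[C@H]1CC(=O)OC2=C1C(=O)C(=C[C@H]4C[C@@H](C(C)=C)C4(C)C)C3=C2C(=O)[C@H](C)[C@@H](C)O3 | intermediate
24 | (4S,8R,9R)-6-{[(1R,3S)-2,2-dimethyl-3-(prop-1-en-2-yl)cyclobutyl]methyl}-5-hydroxy-8,9-dimethyl-4-pentyl-3,4,8,9-tetrahydro-2H,10H-pyrano[2,3-f]chromene-2,10-dione | CCCCC[C@H]1CC(=O)Oc2c1c(O)c(C[C@H]4C[C@@H](C(C)=C)C4(C)C)c3c2C(=O)[C@H](C)[C@@H](C)O3 | intermediate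
25 | prenol (3-methylbut-2-en-1-ol) | CC(C)=CCO | starting material
26 | 3-methylbut-2-en-1-yl (3S)-3-[(2R,3R)-8-{[(1R,3S)-2,2-dimethyl-3-(prop-1-en-2-yl)cyclobutyl]methyl}-5,7-dihydroxy-2,3-dimethyl-4-oxochroman-6-yl]octanoate (present as dipotassium bis-phenoxide; drawn neutral) | CCCCC[C@@H](CC(=O)OCC=C(C)C)c1c(O)c(C[C@H]3C[C@@H](C(C)=C)C3(C)C)c2O[C@H](C)[C@@H](C)C(=O)c2c1O | intermediate
27 | CNP0208815.1, (3S)-3-[(2R,3R,8R)-8-{[(1R,3S)-2,2-dimethyl-3-(prop-1-en-2-yl)cyclobutyl]methyl}-5-hydroxy-2,3-dimethyl-8-(3-methylbut-2-en-1-yl)-4,7-dioxo-3,4,7,8-tetrahydro-2H-chromen-6-yl]octanoic acid | C=C(C)[C@@H]1C[C@H](C[C@@]2(CC=C(C)C)C(=O)C([C@@H](CCCCC)CC(=O)O)=C(O)C3=C2O[C@H](C)[C@@H](C)C3=O)C1(C)C | target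

**Totals**
Total step count: 11. Longest linear sequence: 7 steps (4, 6, 7, 8, 9, 10, 11).

**Three steps most likely to fail**

Step 11 (the proposed new step). Possible failures:
- slow ionisation of a prenyl alkanoate
- attack through C6 or persistent O-prenylation
- poor facial control at C8

The fallback uses known chemistry, sets out from 24 and comes back at 27. NaOMe in MeOH at 0 °C opens the lactone to the ring-opened methyl ester F1. Classical alkylative dearomatisation of its phenoxide with prenyl bromide (NaOMe, MeOH, 0 °C), as practised for lupulone-type acylphloroglucinols, gives the C8-prenylated methyl ester F2 together with the C8-epimeric methyl ester F3. The two are separated by preparative HPLC, and LiOH in THF/H2O hydrolyses F2 to 27.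

Step 10. Possible failures:
- the hindered aldehyde condenses slowly
- 23 tautomerises to a vinylphenol by a 1,5-hydrogen shift
- 23 is trapped by the cis isopropenyl group in a pinane-type closure
- 9 epimerises on long heating

The fallback replaces the quinone methide by a cross-coupling, sets out from 9 and 21 and comes back at 24. NaBH4 reduces 9 to the cyclobutylmethanol F4. I2/PPh3/imidazole converts it into the cyclobutylmethyl iodide F5. Zn dust with LiCl in THF inserts to give the alkylzinc iodide F6. N-iodosuccinimide in MeCN iodinates 21 at its only free ring carbon to give the aryl iodide F7. Negishi coupling of F7 with slowly added F6 (Pd(OAc)2, SPhos, THF, rt) gives 24.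

Step 1. A branched alkenyl Grignard reagent on an α-substituted cyclopentenone may give low ee, and the magnesium enolate may equilibrate before methylation. The fallback gives up asymmetric catalysis, sets out from 1 and 2 and comes back at 4. The same addition and methylation with CuBr·SMe2 and no chiral ligand gives the racemic ketone F8. This is resolved by preparative supercritical-fluid chromatography on a chiral stationary phase, and the (S)-enantiomer is 4.

**Further compounds**
F1 | step 11 | methyl (3S)-3-[(2R,3R)-8-{[(1R,3S)-2,2-dimethyl-3-(prop-1-en-2-yl)cyclobutyl]methyl}-5,7-dihydroxy-2,3-dimethyl-4-oxochroman-6-yl]octanoate | CCCCC[C@@H](CC(=O)OC)c1c(O)c(C[C@H]3C[C@@H](C(C)=C)C3(C)C)c2O[C@H](C)[C@@H](C)C(=O)c2c1O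
F2 | step 11 | methyl ester of 27 (8R) | C=C(C)[C@@H]1C[C@H](C[C@@]2(CC=C(C)C)C(=O)C([C@@H](CCCCC)CC(=O)OC)=C(O)C3=C2O[C@H](C)[C@@H](C)C3=O)C1(C)C
F3 | step 11 | C8 epimer of F2 (8S) | C=C(C)[C@@H]1C[C@H](C[C@]2(CC=C(C)C)C(=O)C([C@@H](CCCCC)CC(=O)OC)=C(O)C3=C2O[C@H](C)[C@@H](C)C3=O)C1(C)C
F4 | step 10 | [(1S,3S)-2,2-dimethyl-3-(prop-1-en-2-yl)cyclobutyl]methanol | C=C(C)[C@@H]1C[C@H](CO)C1(C)C
F5 | step 10 | (1S,3S)-1-(iodomethyl)-2,2-dimethyl-3-(prop-1-en-2-yl)cyclobutane | C=C(C)[C@@H]1C[C@H](CI)C1(C)C
F6 | step 10 | {[(1S,3S)-2,2-dimethyl-3-(prop-1-en-2-yl)cyclobutyl]methyl}zinc iodide | C=C(C)[C@@H]1C[C@H](C[Zn]I)C1(C)C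
F7 | step 10 | (4S,8R,9R)-5-hydroxy-6-iodo-8,9-dimethyl-4-pentyl-3,4,8,9-tetrahydro-2H,10H-pyrano[2,3-f]chromene-2,10-dione | CCCCC[C@H]1CC(=O)Oc2c1c(O)c(I)c3c2C(=O)[C@H](C)[C@@H](C)O3
F8 | step 1 | racemic 2,2-dimethyl-3-(prop-1-en-2-yl)cyclopentan-1-one | C=C(C)C1CCC(=O)C1(C)C
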